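(The readings were generated by integration for substances that don't exist; scatter was added.)

The product asked about in these flasks is the intermediate, and a short meeting had to say which temperature leaves most of it after 4.0 min.

| flask | substrate | reagent | temperature | remark | time |
|---|---|---|---|---|---|
| teal | 17 mM | 29 mM | 50 °C | run made earlier |  |
| violet | 17 mM | 45 mM | 72 °C | run made earlier |  |
| ochre | 26 mM | 20.4 mM | 50 °C | run made earlier |  |
| north-east | 17 mM | 20.4 mM | 60 °C |  | 4.0 min |
| east | 17 mM | 20.4 mM | 40 °C |  | 4.0 min |
| north | 17 mM | 20.4 mM | 80 °C |  | 4.0 min |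

teal run (percent of the substrate charged)

| time / min | intermediate / % | target / % | substrate / % |
|---|---|---|---|
| 0.500 | 29.8 | 1.4 | 71.5 |
| 0.833 | 42.4 | 2.1 | 58.5 |
| 1.33 | 56.1 | 2.6 | 43.9 |
| 2.00 | 65.6 | 2.0 | 32.9 |
| 4.00 | 82.4 | 4.3 | 12.6 |
| 6.00 | 85.2 | 6.9 | 6.7 |

violet run (percent of the substrate charged)

| time / s | intermediate / % | target / % | substrate / % |
|---|---|---|---|
| 20.0 | 74.1 | 4.1 | 21.4 |
| 40.0 | 84.2 | 7.7 | 6.0 |
| 60.0 | 82.5 | 11.6 | 1.9 |
| 80.0 | 79.8 | 13.7 | 0 |
| 90.0 | 78.1 | 13.2 | 0 |
| 120 | 69.7 | 16.6 | 0 |

ochre run (percent of the substrate charged)

| time / min | intermediate / % | target / % | substrate / % |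
|---|---|---|---|
| 1.33 | 39.1 | 1.6 | 59.9 |
| 2.50 | 51.2 | 0.6 | 44.5 |
| 4.00 | 61.0 | 2.3 | 38.5 |
| 5.00 | 60.6 | 1.7 | 33.4 |
| 6.00 | 62.2 | 4.2 | 30.3 |

(readings scatter by 1 percentage point)

- the flask with the highest amount of intermediate, in percent of the substrate charged ("all alike" if they lie within 1.5 percentage points) (north-east / east / north / all alike)
- final intermediate, as a percentage of the substrate charged, in north-east
- final intermediate, as a percentage of the substrate charged, in east
- final intermediate, as a percentage of the substrate charged, in north



The kineticist opened with the violet run. Once substrate read 0%, intermediate fell from 79.8% to 69.7%, which she took as a first-order loss constant of 0.203 min⁻¹. Treating substrate and reagent as reacting one to one, she read a making constant of 0.127 mM⁻¹ min⁻¹ there and 0.0282 mM⁻¹ min⁻¹ in the teal run.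

The plant chemist objected that teal's loss constant, 0.0162 min⁻¹, read from target and not from intermediate as in violet, rests on a target gain of 4.9 percentage points against a scatter of 1 point. It was minuted as rough.

The kineticist then proposed dividing the loss constant by the making constant, so that time drops out. At one temperature, with intermediate made and lost by these two steps, intermediate grows while substrate times reagent over intermediate, all in mM, stands above that quotient, and shrinks below it. The quotient read 0.576 mM in teal and 1.59 mM in violet, the hotter run, higher there. Interpolated in its logarithm, it gives 0.915 mM for north-east: the balance concentration, loss constant of intermediate over making constant.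

The plant chemist applied it to north-east, where substrate, at 17 mM against 20.4 mM of reagent, is the limiting reagent. Guessing 0.7 of the charge as intermediate, the crossing comes at 2.01 mM substrate. With a making constant of 0.0560 mM⁻¹ min⁻¹, the reckoning puts that at 4.24 min, close to the time asked. The meeting committed to north-east.

The forecast also named north-east, with 72% there, 49.5% in east and 17% in north, the last “heavily degraded”.

The flasks give 73.0% in north-east, 51.2% in east and 21.0% in north, so north-east holds the most.

    target → over-reaction product (k = 0.206 min⁻¹, Ea = 100 kJ mol⁻¹)
    substrate + reagent → intermediate + by-product (k = 55.8 M⁻¹ min⁻¹, Ea = 66.0 kJ mol⁻¹)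
    2 substrate → self-condensation product (k = 0.00769 M⁻¹ min⁻¹, Ea = 77.0 kJ mol⁻¹)
    intermediate → target (k = 0.0594 min⁻¹, Ea = 99.0 kJ mol⁻¹)
    (constants at 60 °C)

North-east held 12.8% substrate and 27.3% of its reagent at 4.00 min, and the temperature between east and north that gives the highest intermediate at that time is 57.4 °C. That state of north-east puts substrate times reagent over intermediate at 0.977 mM, beside the balance concentration of 0.915 mM reckoned from the runs. For east the same line, carried below teal's temperature, gives 0.363 mM. Read at 10.0 min, east stands at 2.56 mM, above it, with 72.4% intermediate; read at 40.0 min, it stands at 0.194 mM, below it, with 78.7%.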